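An hour was my unit, but not the same hour in each flask: I reckoned in noon-clock hours, a run's time multiplied by the square root of its starting [starting material] over noon's.

| flask | starting material | reagent in the second phase | remark | time | volume of the second phase over the first |
|---|---|---|---|---|---|
| spring | 0.010 M | 1.5 equiv | run made earlier |  |  |
| noon | 0.040 M | 1.5 equiv | run made earlier |  |  |
| flask | 0.020 M | 1.50 equiv |  | 3.0 h | 1.0 |

| run | time / h | target / % | starting material / % |
|---|---|---|---|
| spring | 0.200 | 2 | 102 |
| spring | 0.333 | 3 | 99 |
| spring | 0.667 | 4 | 94 |
| spring | 1.33 | 11 | 88 |
| spring | 2.50 | 26 | 71 |
| noon | 0.500 | 8 | 92 |
| noon | 1.00 | 21 | 76 |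
| noon | 1.33 | 30 | 68 |
| noon | 2.00 | 42 | 51 |
| noon | 2.50 | 50 | 41 |

(standard deviation of a reading: 1.5 percentage points)

- in the second phase: reagent in the second phase; everything else is in the first
- charges count per volume of the first phase; a concentration in a rate is the amount of a species over the volume of its own phase; every rate counts per litre of the first phase
- candidate steps: reagent in the reaction phase <-> reagent in the second phase; starting material + reagent in the reaction phase -> target; reagent in the reaction phase + target -> over-reacted product
- the earlier runs hold the two phases in the same ratio of volumes as the flask asked about

- amount of target at 3.0 h, in percent of the starting material charged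
- part of the starting material charged that has reacted at 3.0 h

1. Both runs began slowly, an induction period. I assumed that the reagent in the reaction phase builds up by slow transfer from the second phase. Then, at equal equivalents, L, the logarithm of charged over left, should grow with starting [starting material] times time squared, and equal noon-clock times should give equal percentages.

2. As a check, spring at 2.50 h reads 1.25 h on that clock, and its 71% falls between noon's 76% and 68%.

3. I read the starting rate off noon's reading at 1.00 h, where L was 0.274. The flask at 3.0 h reads 2.12 h on the noon clock, so unslowed L reaches 1.23, or 70.8% reacted.

4. That first answer ignored the slowing. Noon's readings kept a factor 0.613 of the square law, counted from its reading at 1.00 h, at 2.00 h and 0.520 at 2.50 h.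

5. Going round again with 0.591 at the flask's clock, L became 0.727, so I expected 51.8% reacted. Noon's target readings at that clock gave 43.9%.

6. The forecast said 45% target and 52% reacted, each more than my own figure : “Selectivity depends on conversion, so it carries over.”

The flask gave 43.6% target with 49.7% reacted, and the forecast stands within its margins. The flask's target has moved by 5 points at 2.51 h and at 3.68 h, which are 1.78 h and 2.60 h on the noon clock. A run showing the flask's clock out by that much would put its target 5 points from the computed value.

    reagent in the reaction phase ⇌ reagent in the second phase, rate k1*([reagent in the reaction phase] - [reagent in the second phase]/K1) per volume of the first phase (partition coefficient = 0.381, kL = 7.49 × 10⁻⁵ /s)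
    starting material + reagent in the reaction phase → target (k = 0.00622 /M/s)
    reagent in the reaction phase + target → over-reacted product (k = 0.00219 /M/s)

Read at 2.0 h, the same flask stands at 1.41 h on the noon clock, and noon's readings there give 65.9% starting material left and 31.5% target. The computed flask at that time holds 65.7% starting material and 31.7% target.

All runs were generated by integration with constants of no real substance, noise included.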